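**Plan**

- Retrosynthesis: cut the two prenyl C=C bonds (back to allyl groups), then the two aryl C3–CH2 bonds (back to a bis(4-O-allyl) ether), then the two aryl C5–CH bonds at the bridging methine, then the O4–allyl bond and last the aryl C1–acyl bond.
- Forward: no ring is formed. Phloroglucinol is C-acylated, O-allylated at O4, two such units are joined through 6-methylheptanal, both allyl groups are moved from O4 to C3 in one operation, and both are then converted to prenyl.
- Enabling feature: on each of rings A and B (C1 acyl, C2/C4/C6 hydroxyl, C3 prenyl, C5 bridge), C3 is the only unsubstituted carbon ortho to the C4 hydroxyl, which is para to the ketone and the one phenol not ortho to the acyl group. The other ortho carbon, C5, is blocked by the bridge.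
- Stereochemistry: both (R) centres come from (R)-2-methylbutanoic acid and are carried through unchanged. The bridging methine bears two identical arms and is not a stereocentre.

Key step: step 5

Remark: the sp3 carbons created in the transient species 8, 10, 11 and 12 (the carbinol carbon, the dienone C3, and the bridging methine while the two rings differ) arise as mixtures and are left undefined, since they all vanish in the isolated compounds 9 and 13; 6-methylheptanal is taken as a purchasable aldehyde.

**Route**

Step 1
Reactants: 1 (R)-2-methylbutanoic acid
Product: 2 (R)-2-methylbutanoyl chloride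
Conditions: (COCl)2 (1.2 equiv), DMF (cat.), CH2Cl2, 0 °C to rt; concentrated, used crude
Reagents that add atoms: oxalyl chloride, O=C(Cl)C(=O)Cl
Why: Chlorination of a carboxylic acid by oxalyl chloride under catalytic Vilsmeier activation runs without base, so no ketene can form and the alpha stereocentre of 1 should pass into 2 unchanged.

Step 2
Reactants: 3 phloroglucinol; 2 (R)-2-methylbutanoyl chloride
Product: 4 (R)-2-methyl-1-(2,4,6-trihydroxyphenyl)butan-1-one
Conditions: AlCl3 (4 equiv), CH2Cl2/MeNO2, 0 °C to rt; then ice, 1 M HCl
Reagents that add atoms: none
Why: Friedel–Crafts C-acylation of the strongly activated phloroglucinol ring with an acyl chloride and AlCl3 is the standard entry to acylphloroglucinols, should stop at the mono-ketone because the aluminium-chelated aryl ketone is deactivated, and should spare the alpha stereocentre because the ketone is held as its chelate and no base is present.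

Step 3
Reactants: 4 (R)-2-methyl-1-(2,4,6-trihydroxyphenyl)butan-1-one; 5 allyl bromide
Product: 6 (R)-1-[4-(allyloxy)-2,6-dihydroxyphenyl]-2-methylbutan-1-one
Conditions: allyl bromide (1.0 equiv), K2CO3 (1.1 equiv), acetone, rt
Reagents that add atoms: none
Why: Williamson etherification with one equivalent of a mild base should alkylate O4 selectively, because the hydroxyl para to the ketone is the most acidic (a vinylogous acid) and the only one not held in a hydrogen bond to the carbonyl oxygen, and K2CO3 in acetone at room temperature should not epimerise the alpha centre.

Step 4
Reactants: 6 (R)-1-[4-(allyloxy)-2,6-dihydroxyphenyl]-2-methylbutan-1-one (two molecules); 7 6-methylheptanal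
Product: 9 bis(4-O-allyl) dimer, via benzylic carbinol 8 (not isolated)
Conditions: 6 (3 equiv), 7 (1 equiv, slow addition), TsOH·H2O (10 mol %), MeCN, 0 °C to rt; excess 6 recovered
Reagents that add atoms: none
Why: Acid-catalysed Friedel–Crafts hydroxyalkylation of the electron-rich ring at C3 (equivalent to C5) gives carbinol 8, which ionises to a benzylic cation (a protonated ortho-quinone methide) that a second molecule of 6 captures in a Friedel–Crafts alkylation; the excess of 6 and the slow addition of 7 should hold back further condensation at the remaining free carbon, and the new methine is not a stereocentre because its two aryl arms are identical.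

Step 5
Reactants: 9 bis(4-O-allyl) dimer
Product: 13 bis(C-allyl) dimer, via mono-dienone 10 (not isolated), via mono-C-allyl phenol 11 (not isolated), via second dienone 12 (not isolated)
Conditions: degassed 1,2-dichlorobenzene, 180 °C, sealed tube, Ar
Reagents that add atoms: none
Why: Each aryl allyl ether should undergo a concerted suprafacial [3,3]-sigmatropic shift through a chair-like six-membered transition state, breaking the O4–CH2 bond and joining the allyl terminus to C3 to give a 6-allylcyclohexa-2,4-dienone (10, then 12) that enolises at once to the phenol (11, then 13). The closest known reaction type is the thermal ortho-Claisen rearrangement of allyl aryl ethers, here run on both rings in one flask. No ring closes and no lasting stereocentre is created, since the sp3 carbon of each dienone is flattened again on enolisation. The selectivity needed is regiochemical, C3 against C5: C5 carries the bridging methine, so a shift onto it gives a dienone that cannot enolise and returns by the reverse shift, and the material should drain through the free C3. The medium is neutral and aprotic, so the two enolisable (R) centres next to the ketones and the acid-sensitive diarylmethine should be left alone, and the chelated hydroxyls at C2 and C6 take no part. An allyl group is moved instead of a prenyl group because the shift inverts the three-carbon unit, which is invisible for allyl but would deliver a 1,1-dimethylallyl group from a prenyl ether.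

Step 6
Reactants: 13 bis(C-allyl) dimer
Product: 14 target, 1,1-bis{2,4,6-trihydroxy-3-[(R)-2-methylbutanoyl]-5-(3-methylbut-2-enyl)phenyl}-6-methylheptane
Conditions: second-generation Grubbs catalyst (H2IMes)(PCy3)Cl2Ru=CHPh (10 mol %), 2-methyl-2-butene (large excess)/CH2Cl2, 40 °C, sealed tube
Reagents that add atoms: 2-methyl-2-butene, CC=C(C)C
Why: Olefin cross-metathesis of a terminal allyl arene with 2-methyl-2-butene transfers an isopropylidene unit and releases propene, a well-used way to turn ortho-allylphenols into prenylphenols that tolerates free phenols and aryl ketones, and the large excess of the volatile olefin should suppress homodimerisation and carry both allyl groups through to prenyl.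

**Compound list**

1 | (R)-2-methylbutanoic acid | CC[C@@H](C)C(=O)O | starting material
2 | (R)-2-methylbutanoyl chloride | CC[C@@H](C)C(=O)Cl | intermediate
3 | phloroglucinol (benzene-1,3,5-triol) | Oc1cc(O)cc(O)c1 | starting material
4 | (R)-2-methyl-1-(2,4,6-trihydroxyphenyl)butan-1-one | CC[C@@H](C)C(=O)c1c(O)cc(O)cc1O | intermediate
5 | allyl bromide | C=CCBr | starting material
6 | (R)-1-[4-(allyloxy)-2,6-dihydroxyphenyl]-2-methylbutan-1-one | CC[C@@H](C)C(=O)c1c(O)cc(OCC=C)cc1O | intermediate
7 | 6-methylheptanal | CC(C)CCCCC=O | starting material
8 | benzylic carbinol, (2R)-1-[4-(allyloxy)-2,6-dihydroxy-3-(1-hydroxy-6-methylheptyl)phenyl]-2-methylbutan-1-one, carbinol carbon undefined | CC[C@@H](C)C(=O)c1c(O)cc(OCC=C)c(C(O)CCCCC(C)C)c1O | intermediate (not isolated)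
9 | bis(4-O-allyl) dimer, 1,1-bis{6-(allyloxy)-2,4-dihydroxy-3-[(R)-2-methylbutanoyl]phenyl}-6-methylheptane | CC[C@@H](C)C(=O)c1c(O)cc(OCC=C)c(C(CCCCC(C)C)c2c(OCC=C)cc(O)c(C(=O)[C@H](C)CC)c2O)c1O | intermediate (key-step precursor)
10 | mono-dienone: ring A as 6-allylcyclohexa-2,4-dienone (C4 carbonyl, C3 sp3 bearing the allyl group), ring B still the aryl allyl ether | CC[C@@H](C)C(=O)C1=C(O)C(CC=C)C(=O)C(C(CCCCC(C)C)c2c(OCC=C)cc(O)c(C(=O)[C@H](C)CC)c2O)=C1O | intermediate (not isolated)
11 | mono-C-allyl phenol: ring A 3-allyl-2,4,6-trihydroxy, ring B still the 4-O-allyl ether | CC[C@@H](C)C(=O)c1c(O)c(CC=C)c(O)c(C(CCCCC(C)C)c2c(OCC=C)cc(O)c(C(=O)[C@H](C)CC)c2O)c1O | intermediate (not isolated)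
12 | second dienone: ring A as in 13, ring B as 6-allylcyclohexa-2,4-dienone | CC[C@@H](C)C(=O)c1c(O)c(CC=C)c(O)c(C(CCCCC(C)C)C2=C(O)C(C(=O)[C@H](C)CC)=C(O)C(CC=C)C2=O)c1O | intermediate (not isolated)
13 | bis(C-allyl) dimer, 1,1-bis{3-allyl-2,4,6-trihydroxy-5-[(R)-2-methylbutanoyl]phenyl}-6-methylheptane | CC[C@@H](C)C(=O)c1c(O)c(CC=C)c(O)c(C(CCCCC(C)C)c2c(O)c(CC=C)c(O)c(C(=O)[C@H](C)CC)c2O)c1O | intermediate (key-step product)
14 | 1,1-bis{2,4,6-trihydroxy-3-[(R)-2-methylbutanoyl]-5-(3-methylbut-2-enyl)phenyl}-6-methylheptane (CNP0245910.1) | CC[C@@H](C)C(=O)c1c(O)c(CC=C(C)C)c(O)c(C(CCCCC(C)C)c2c(O)c(CC=C(C)C)c(O)c(C(=O)[C@H](C)CC)c2O)c1O | target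

**Count and risks**

Total steps: 6. Longest linear sequence: 6 steps (1 → 2 → 4 → 6 → 9 → 13 → 14).

Steps most likely to fail:

1. Step 5. At 180 °C the dimer may fragment at the bridging methine (loss of an aryl group from the blocked C5 dienone or through an ortho-quinone methide), a freshly formed allyl group may cyclise onto a neighbouring hydroxyl, or the ketone alpha centres may slowly epimerise. The fallback moves the sigmatropic shift ahead of the bridging. It sets out from 6, which is heated alone in degassed 1,2-dichlorobenzene at 180 °C; its two ortho carbons are equivalent and free, so it should give (R)-1-(3-allyl-2,4,6-trihydroxyphenyl)-2-methylbutan-1-one F1. Two equivalents of this phenol are then condensed with 7 under the acid conditions of step 4 (TsOH·H2O, MeCN, rt). Only C5 is free, so the condensation can stop only at the dimer, and the route is rejoined at 13.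

2. Step 4. Condensation may continue at the remaining free ring carbon of the product to give trimers and oligomers, or the benzylic cation may lose a proton to an alkenyl arene before the second ring adds. The fallback splits the bridging into two controlled stages through a stable ortho-quinone methide precursor. It sets out from 6, which is combined with 7 and morpholine (EtOH, rt to 60 °C) in a phenolic Mannich (Betti) reaction to give the morpholine Mannich base (2R)-1-{4-(allyloxy)-2,6-dihydroxy-3-[6-methyl-1-(morpholin-4-yl)heptyl]phenyl}-2-methylbutan-1-one F2, which is purified. Heating this base with an excess of 6 (toluene, 100 °C) expels morpholine, and the ortho-quinone methide so formed is trapped by 6 in the absence of free aldehyde, rejoining the route at 9.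

3. Step 3. The ambident phenoxide may be allylated on carbon instead of oxygen, or a second allyl group may enter at O2. The fallback replaces phenoxide alkylation by a Mitsunobu etherification. It sets out from 4, which is treated with allyl alcohol, PPh3 and diisopropyl azodicarboxylate (THF, 0 °C to rt). Only the non-chelated, most acidic hydroxyl at C4 should be engaged, and no free phenoxide is present to alkylate on carbon. The route is rejoined at 6, and no new compound arises (entry F0).

Further compounds
F1 | step 5 | (R)-1-(3-allyl-2,4,6-trihydroxyphenyl)-2-methylbutan-1-one | CC[C@@H](C)C(=O)c1c(O)cc(O)c(CC=C)c1O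
F2 | step 4 | (2R)-1-{4-(allyloxy)-2,6-dihydroxy-3-[6-methyl-1-(morpholin-4-yl)heptyl]phenyl}-2-methylbutan-1-one, aminal-type benzylic carbon undefined | CC[C@@H](C)C(=O)c1c(O)cc(OCC=C)c(C(CCCCC(C)C)N2CCOCC2)c1O
F0 | step 3 | none | none
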